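**Strategy.** Everything rests on disconnecting the bond between the ring oxygen and the methyl-bearing quaternary carbon C5 of the saturated γ-lactone (ring C). An acyclic bis-epoxy N,N-dimethylamide is zipped up by acid in one operation: the amide oxygen opens one trisubstituted epoxide at its tertiary carbon, closing ring C with inversion, and the hydroxyl released opens the second epoxide at its tertiary carbon, closing the oxolane (ring B). The step exploits that C5 of ring C and C5 of ring B are both oxygenated, methyl-bearing quaternary carbons flanking the ring-B methine C2, so two catalytic epoxidations encode all three stereocentres. The residual 1,2-diol becomes a vinyl group for a final cross-metathesis with the butenolide (ring A) side chain.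

Key step: step 7

Remark: (E)-geranyl acetate, 4-methylpenta-1,3-diene and 3-bromofuran-2(5H)-one are taken as commercial; the carbinol centre made in step 2 is racemic and is erased in step 3.

**Route**

Step 1
Reactants: 1 geranyl acetate [(2E)-3,7-dimethylocta-2,6-dien-1-yl acetate]
Product: 3 (2E)-3-methyl-6-oxohex-2-en-1-yl acetate, via ozonide 2 (not isolated)
Conditions: O3 (1.0 equiv, indicator end-point), CH2Cl2, −78 °C; then Me2S, −78 °C → rt
Reagents that add atoms: ozone, [O-][O+]=O
Why: Chemoselective ozonolysis with reductive work-up: the distal trisubstituted alkene is more electron-rich than the one carrying the allylic acetate and should be cleaved first.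

Step 2
Reactants: 3 (2E)-3-methyl-6-oxohex-2-en-1-yl acetate; 4 isopropenylmagnesium bromide
Product: 5 (2E)-6-hydroxy-3,7-dimethylocta-2,7-dien-1-yl acetate (racemic at C6)
Conditions: THF, −78 °C; then H2O (aq. NH4Cl buffer)
Reagents that add atoms: isopropenylmagnesium bromide (4), CC(=C)[Mg]Br
Why: Grignard 1,2-addition to the aldehyde should outrun attack on the acetate at −78 °C; the new carbinol centre is formed as a racemate and is destroyed in step 3.

Step 3
Reactants: 5 (2E)-6-hydroxy-3,7-dimethylocta-2,7-dien-1-yl acetate; 6 N,N-dimethylacetamide dimethyl acetal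
Product: 8 (2E,6E)-10-(dimethylamino)-3,7-dimethyl-10-oxodeca-2,6-dien-1-yl acetate, via ketene N,O-acetal 7 (not isolated)
Conditions: toluene, 110 °C, MeOH distilled off
Reagents that add atoms: N,N-dimethylacetamide dimethyl acetal (6), CC(OC)(OC)N(C)C
Why: Eschenmoser–Claisen rearrangement: the ketene N,O-acetal undergoes a chair [3,3] shift with the chain equatorial, which should give the (E)-trisubstituted alkene and the γ,δ-unsaturated dimethylamide while erasing the carbinol centre.

Step 4
Reactants: 8 (2E,6E)-10-(dimethylamino)-3,7-dimethyl-10-oxodeca-2,6-dien-1-yl acetate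
Product: 9 (2E)-5-[(2R,3R)-3-[3-(dimethylamino)-3-oxopropyl]-3-methyloxiran-2-yl]-3-methylpent-2-en-1-yl acetate
Conditions: D-fructose-derived Shi ketone (1,2:4,5-di-O-isopropylidene-β-D-erythro-2,3-hexodiulo-2,6-pyranose, 0.3 equiv), KHSO5 (as its triple salt with KHSO4 and K2SO4), K2CO3, Bu4NHSO4 (cat.), MeCN/dimethoxymethane/aq. Na2B4O7–Na2EDTA buffer (pH 10.5), 0 °C
Reagents that add atoms: potassium peroxymonosulfate, [K+].[O-]S(=O)(=O)OO
Why: Shi asymmetric epoxidation: the chiral dioxirane should attack the electron-rich distal alkene through a spiro transition state to set the (R,R)-epoxide, while the alkene bearing the allylic acetate is inductively deactivated.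

Step 5
Reactants: 9 (2E)-5-[(2R,3R)-3-[3-(dimethylamino)-3-oxopropyl]-3-methyloxiran-2-yl]-3-methylpent-2-en-1-yl acetate
Product: 10 3-[(2R,3R)-3-[(3E)-5-hydroxy-3-methylpent-3-en-1-yl]-2-methyloxiran-2-yl]-N,N-dimethylpropanamide
Conditions: K2CO3 (0.2 equiv), MeOH, 0 °C
Reagents that add atoms: none
Why: Mild transesterification should remove the acetate without touching the tertiary amide or the epoxide, unmasking the allylic alcohol needed for the directed epoxidation.

Step 6
Reactants: 10 3-[(2R,3R)-3-[(3E)-5-hydroxy-3-methylpent-3-en-1-yl]-2-methyloxiran-2-yl]-N,N-dimethylpropanamide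
Product: 11 3-[(2R,3R)-3-{2-[(2S,3S)-3-(hydroxymethyl)-2-methyloxiran-2-yl]ethyl}-2-methyloxiran-2-yl]-N,N-dimethylpropanamide
Conditions: Ti(OiPr)4 (0.2 equiv), L-(+)-diethyl tartrate (0.25 equiv), tBuOOH (anhydrous, 2 equiv), 4 Å molecular sieves, CH2Cl2, −20 °C; non-acidic work-up (saturated aq. Na2SO4)
Reagents that add atoms: tert-butyl hydroperoxide, CC(C)(C)OO
Why: Sharpless asymmetric epoxidation: the L-(+)-tartrate complex should deliver oxygen to the allylic alcohol face that gives the (2S,3S)-epoxy alcohol (reagent control); the remote epoxide and the amide are inert.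

Step 7
Reactants: 11 3-[(2R,3R)-3-{2-[(2S,3S)-3-(hydroxymethyl)-2-methyloxiran-2-yl]ethyl}-2-methyloxiran-2-yl]-N,N-dimethylpropanamide
Product: 14 (5S)-5-[(2R,5R)-5-[(1S)-1,2-dihydroxyethyl]-5-methyloxolan-2-yl]-5-methyloxolan-2-one, via monocyclic iminium ether 12 (not isolated), via bicyclic iminium ether 13 (not isolated)
Conditions: (±)-camphor-10-sulfonic acid (1.3 equiv), CH2Cl2, −20 → 0 °C; then H2O/NaOAc–AcOH buffer (pH 5), rt
Reagents that add atoms: water, O
Why: Protonation of the (2R,3R)-epoxide lets the amide carbonyl oxygen, the strongest internal nucleophile, attack its proximal tertiary carbon in a 5-exo-tet opening (neighbouring-group participation, as in halolactonisation of tertiary amides), which closes ring C as an iminium ether with inversion at that carbon and releases the secondary hydroxyl with retention. That hydroxyl then opens the protonated (2S,3S)-epoxy alcohol at its tertiary carbon, again 5-exo-tet with inversion, closing oxolane ring B, and aqueous work-up hydrolyses the iminium ether to the γ-lactone and dimethylamine. The closest known reaction type is the acid-promoted, exo-selective polyepoxide-opening cascade of polyether synthesis. The lactone quaternary centre (S) should arise by inversion of the R epoxide carbon set in step 4, the adjacent ring-B methine (R) is the untouched epoxide carbon of step 4, and the ring-B quaternary centre (R) should arise by inversion of the S epoxide carbon set in step 6, so all three are reagent-controlled and stereospecific. The step needs directional and exo regioselectivity: every productive attack is 5-exo at a tertiary carbon, whereas 6-endo closures or a cascade running the opposite way would require attack at secondary carbons, the one next to the hydroxymethyl group being inductively deactivated as well.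

Step 8
Reactants: 14 (5S)-5-[(2R,5R)-5-[(1S)-1,2-dihydroxyethyl]-5-methyloxolan-2-yl]-5-methyloxolan-2-one
Product: 15 (5S)-5-[(2R,5R)-5-ethenyl-5-methyloxolan-2-yl]-5-methyloxolan-2-one
Conditions: PPh3 (4 equiv), imidazole (4 equiv), I2 (3 equiv), toluene, 110 °C
Reagents that add atoms: none
Why: Garegg–Samuelsson deoxygenation: the primary hydroxyl becomes the iodide and the secondary one an alkoxyphosphonium ion, and iodide-induced reductive elimination should give the terminal alkene without touching the adjacent quaternary ring carbon or the lactone.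

Step 9
Reactants: 16 4-methylpenta-1,3-diene; 17 3-bromofuran-2(5H)-one
Product: 19 3-(4-methylpent-3-en-1-yl)furan-2(5H)-one, via alkylborane 18 (not isolated)
Conditions: 9-borabicyclo[3.3.1]nonane (9-BBN), THF, 0 °C → rt; then 17, PdCl2(dppf) (5 mol%), AsPh3 (5 mol%), Cs2CO3, DMF/THF/H2O, rt
Reagents that add atoms: none
Why: 9-BBN should add to the unhindered terminal alkene of the diene with boron at the terminal carbon, and B-alkyl Suzuki–Miyaura coupling (zerovalent palladium) then joins the homoprenyl group to C3 of the butenolide.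

Step 10
Reactants: 19 3-(4-methylpent-3-en-1-yl)furan-2(5H)-one
Product: 20 3-[(3E)-5-hydroxy-4-methylpent-3-en-1-yl]furan-2(5H)-one
Conditions: SeO2 (0.4 equiv), tBuOOH (3 equiv), salicylic acid (0.1 equiv), CH2Cl2, rt
Reagents that add atoms: selenium dioxide (catalytic oxygen carrier), O=[Se]=O; tert-butyl hydroperoxide (terminal oxidant), CC(C)(C)OO
Why: SeO2-catalysed allylic oxidation (ene reaction, then [2,3]-sigmatropic shift) should hydroxylate the (E)-methyl group of the trisubstituted alkene selectively, giving the (E)-allylic alcohol; the electron-poor butenolide alkene is inert.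

Step 11
Reactants: 20 3-[(3E)-5-hydroxy-4-methylpent-3-en-1-yl]furan-2(5H)-one
Product: 21 3-[(3E)-5-bromo-4-methylpent-3-en-1-yl]furan-2(5H)-one
Conditions: CBr4, PPh3, CH2Cl2, 0 °C
Reagents that add atoms: carbon tetrabromide, BrC(Br)(Br)Br
Why: Appel bromination of the primary allylic alcohol should proceed by direct displacement under neutral conditions, without allylic transposition or loss of alkene geometry.

Step 12
Reactants: 21 3-[(3E)-5-bromo-4-methylpent-3-en-1-yl]furan-2(5H)-one; 22 tributyl(vinyl)stannane
Product: 23 3-[(3E)-4-methylhepta-3,6-dien-1-yl]furan-2(5H)-one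
Conditions: Pd2(dba)3 (2.5 mol%), tri(2-furyl)phosphine (10 mol%), THF, 50 °C
Reagents that add atoms: tributyl(vinyl)stannane (22), C=C[Sn](CCCC)(CCCC)CCCC
Why: Stille allyl–vinyl coupling under neutral conditions should deliver the vinyl group to the unsubstituted allyl terminus with retention of the (E)-trisubstituted alkene, giving the skipped diene without exposing the butenolide to base.

Step 13
Reactants: 15 (5S)-5-[(2R,5R)-5-ethenyl-5-methyloxolan-2-yl]-5-methyloxolan-2-one; 23 3-[(3E)-4-methylhepta-3,6-dien-1-yl]furan-2(5H)-one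
Product: 24 (5S)-5-methyl-5-[(2R,5R)-5-methyl-5-[(1E,4E)-4-methyl-7-(2-oxo-2,5-dihydrofuran-3-yl)hepta-1,4-dien-1-yl]oxolan-2-yl]oxolan-2-one (target)
Conditions: second-generation Hoveyda–Grubbs catalyst RuCl2(H2IMes)(=CH–C6H4–2-OiPr) (10 mol%), 1,4-benzoquinone (20 mol%), 23 (3 equiv), CH2Cl2, 40 °C
Reagents that add atoms: none
Why: Olefin cross-metathesis between the terminal alkene of 23 and the vinyl group of 15, which cannot homodimerise because of the adjacent quaternary carbon, should give the (E)-disubstituted alkene for steric reasons; the trisubstituted and butenolide alkenes are too hindered or electron-poor to take part.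

**Compound list**

1 | geranyl acetate, (2E)-3,7-dimethylocta-2,6-dien-1-yl acetate | CC(C)=CCC/C(C)=C/COC(C)=O | starting material
2 | ozonide of 1 at the distal alkene (not isolated) | CC1(C)OOC(CC/C(C)=C/COC(C)=O)O1 | intermediate
3 | (2E)-3-methyl-6-oxohex-2-en-1-yl acetate | O=CCC/C(C)=C/COC(C)=O | intermediate
4 | isopropenylmagnesium bromide | CC(=C)[Mg]Br | starting material
5 | (2E)-6-hydroxy-3,7-dimethylocta-2,7-dien-1-yl acetate (racemic) | CC(=C)C(O)CC/C(C)=C/COC(C)=O | intermediate
6 | N,N-dimethylacetamide dimethyl acetal | CC(OC)(OC)N(C)C | starting material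
7 | ketene N,O-acetal of 5 (not isolated) | C=C(N(C)C)OC(CC/C(C)=C/COC(C)=O)C(C)=C | intermediate
8 | (2E,6E)-10-(dimethylamino)-3,7-dimethyl-10-oxodeca-2,6-dien-1-yl acetate | CN(C)C(=O)CC/C(C)=C/CC/C(C)=C/COC(C)=O | intermediate
9 | (2E)-5-[(2R,3R)-3-[3-(dimethylamino)-3-oxopropyl]-3-methyloxiran-2-yl]-3-methylpent-2-en-1-yl acetate | CN(C)C(=O)CC[C@@]1(C)O[C@@H]1CC/C(C)=C/COC(C)=O | intermediate
10 | 3-[(2R,3R)-3-[(3E)-5-hydroxy-3-methylpent-3-en-1-yl]-2-methyloxiran-2-yl]-N,N-dimethylpropanamide | CN(C)C(=O)CC[C@@]1(C)O[C@@H]1CC/C(C)=C/CO | intermediate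
11 | 3-[(2R,3R)-3-{2-[(2S,3S)-3-(hydroxymethyl)-2-methyloxiran-2-yl]ethyl}-2-methyloxiran-2-yl]-N,N-dimethylpropanamide | CN(C)C(=O)CC[C@@]1(C)O[C@@H]1CC[C@]2(C)O[C@H]2CO | intermediate
12 | monocyclic iminium ether, N-[(5S)-5-[(1R)-1-hydroxy-3-[(2S,3S)-3-(hydroxymethyl)-2-methyloxiran-2-yl]propyl]-5-methyloxolan-2-ylidene]-N-methylmethanaminium camphorsulfonate (not isolated) | OC[C@@H]1O[C@@]1(C)CC[C@@H](O)[C@]2(C)CCC(=[N+](C)C)O2.CC1(C)C2CCC1(CS(=O)(=O)[O-])C(=O)C2 | intermediate
13 | bicyclic iminium ether, N-[(5S)-5-[(2R,5R)-5-[(1S)-1,2-dihydroxyethyl]-5-methyloxolan-2-yl]-5-methyloxolan-2-ylidene]-N-methylmethanaminium camphorsulfonate (not isolated) | OC[C@H](O)[C@@]1(C)CC[C@H]([C@]2(C)CCC(=[N+](C)C)O2)O1.CC1(C)C2CCC1(CS(=O)(=O)[O-])C(=O)C2 | intermediate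
14 | (5S)-5-[(2R,5R)-5-[(1S)-1,2-dihydroxyethyl]-5-methyloxolan-2-yl]-5-methyloxolan-2-one | OC[C@H](O)[C@@]1(C)CC[C@H]([C@]2(C)CCC(=O)O2)O1 | intermediate
15 | (5S)-5-[(2R,5R)-5-ethenyl-5-methyloxolan-2-yl]-5-methyloxolan-2-one | C=C[C@@]1(C)CC[C@H]([C@]2(C)CCC(=O)O2)O1 | intermediate
16 | 4-methylpenta-1,3-diene | C=CC=C(C)C | starting material
17 | 3-bromofuran-2(5H)-one | O=C1OCC=C1Br | starting material
18 | 9-(4-methylpent-3-en-1-yl)-9-borabicyclo[3.3.1]nonane (not isolated) | CC(C)=CCCB1C2CCCC1CCC2 | intermediate
19 | 3-(4-methylpent-3-en-1-yl)furan-2(5H)-one | CC(C)=CCCC1=CCOC1=O | intermediate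
20 | 3-[(3E)-5-hydroxy-4-methylpent-3-en-1-yl]furan-2(5H)-one | OC/C(C)=C/CCC1=CCOC1=O | intermediate
21 | 3-[(3E)-5-bromo-4-methylpent-3-en-1-yl]furan-2(5H)-one | BrC/C(C)=C/CCC1=CCOC1=O | intermediate
22 | tributyl(vinyl)stannane | C=C[Sn](CCCC)(CCCC)CCCC | starting material
23 | 3-[(3E)-4-methylhepta-3,6-dien-1-yl]furan-2(5H)-one | C=CC/C(C)=C/CCC1=CCOC1=O | intermediate
24 | (5S)-5-methyl-5-[(2R,5R)-5-methyl-5-[(1E,4E)-4-methyl-7-(2-oxo-2,5-dihydrofuran-3-yl)hepta-1,4-dien-1-yl]oxolan-2-yl]oxolan-2-one | C/C(=C\CCC1=CCOC1=O)C/C=C/[C@@]1(C)CC[C@H]([C@]2(C)CCC(=O)O2)O1 | target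

**Step count and risks**

Total: 13 steps. Longest linear sequence: 9 steps (steps 1–8, then step 13); steps 9–12 form the convergent branch.

Most likely to fail:

1. Step 7. The risk is premature or misdirected epoxide opening: attack by water or the counter-ion on the 2,3-epoxy alcohol before the secondary hydroxyl is released, a 6-endo closure, or a Meinwald-type rearrangement at a tertiary epoxide carbon. The fallback uncouples the two closures and sets out from 10. Acid treatment of the mono-epoxide (camphor-10-sulfonic acid, CH2Cl2; then buffered water) closes ring C alone by the same amide-oxygen attack and should give (5S)-5-[(1R,4E)-1,6-dihydroxy-4-methylhex-4-en-1-yl]-5-methyloxolan-2-one F1. Sharpless epoxidation of its allylic alcohol (Ti(OiPr)4, L-(+)-diethyl tartrate, tBuOOH) should give (5S)-5-[(1R)-1-hydroxy-3-[(2S,3S)-3-(hydroxymethyl)-2-methyloxiran-2-yl]propyl]-5-methyloxolan-2-one F2. Catalytic acid (or the titanium alkoxide already present) then closes ring B by 5-exo opening at the tertiary carbon, and the route is rejoined at 14.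

2. Step 13. The risk is slow engagement of the hindered vinyl group next to the quaternary carbon, with self-metathesis of 23 and migration of the skipped-diene double bonds taking over. The fallback replaces metathesis by an allyl–alkenyl cross-coupling and sets out from 14 and 21 (it also bypasses steps 8 and 12). NaIO4 cleavage of the diol (THF/H2O) should give (2R,5R)-2-methyl-5-[(2S)-2-methyl-5-oxooxolan-2-yl]oxolane-2-carbaldehyde F3. Takai-type boryl olefination (CrCl2, Cl2CHBpin, LiI, THF) should give the (E)-alkenylboronate (5S)-5-methyl-5-[(2R,5R)-5-methyl-5-[(E)-2-(4,4,5,5-tetramethyl-1,3,2-dioxaborolan-2-yl)ethenyl]oxolan-2-yl]oxolan-2-one F4. Suzuki–Miyaura coupling of F4 with allylic bromide 21 (Pd(PPh3)4, K3PO4, THF/H2O, rt) then rejoins the route at 24.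

3. Step 9. The risk is base-induced ring opening or γ-deprotonation of the bromobutenolide, protodebromination, or β-hydride elimination from the alkylpalladium intermediate. The fallback is a base-free Negishi alkylation and sets out from 17. Commercial 5-bromo-2-methylpent-2-ene F5 is converted with zinc dust and LiCl in THF into (4-methylpent-3-en-1-yl)zinc bromide F6, which is coupled with 17 (Pd2(dba)3, SPhos, THF, rt) to rejoin the route at 19.

**Further compounds**

F1 | step 7 | (5S)-5-[(1R,4E)-1,6-dihydroxy-4-methylhex-4-en-1-yl]-5-methyloxolan-2-one | OC/C=C(C)/CC[C@@H](O)[C@]1(C)CCC(=O)O1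
F2 | step 7 | (5S)-5-[(1R)-1-hydroxy-3-[(2S,3S)-3-(hydroxymethyl)-2-methyloxiran-2-yl]propyl]-5-methyloxolan-2-one | OC[C@@H]1O[C@@]1(C)CC[C@@H](O)[C@]2(C)CCC(=O)O2
F3 | step 13 | (2R,5R)-2-methyl-5-[(2S)-2-methyl-5-oxooxolan-2-yl]oxolane-2-carbaldehyde | O=C[C@@]1(C)CC[C@H]([C@]2(C)CCC(=O)O2)O1
F4 | step 13 | (5S)-5-methyl-5-[(2R,5R)-5-methyl-5-[(E)-2-(4,4,5,5-tetramethyl-1,3,2-dioxaborolan-2-yl)ethenyl]oxolan-2-yl]oxolan-2-one | CC1(C)OB(/C=C/[C@@]2(C)CC[C@H]([C@]3(C)CCC(=O)O3)O2)OC1(C)C
F5 | step 9 | 5-bromo-2-methylpent-2-ene | CC(C)=CCCBr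
F6 | step 9 | (4-methylpent-3-en-1-yl)zinc bromide | CC(C)=CCC[Zn]Br
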